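**Retrosynthetic overview**

1. Bisoflavolin H ⇐ fourfold O‑demethylation of tetramethyl ether 20 ⇐ copper‑catalysed diaryl ether coupling of aryl bromide 14 (C4' of unit 1, the chlorinated isoflavone) with the C8 phenol 19 of tri‑O‑methylgenistein (unit 2, made from genistein by methylation, C8 bromination and borylation–oxidation).
2. Feature the route rests on: in unit 1 (chromone numbering) C7, C8 and C8a carry oxygen, chlorine and O1 in a row, and C4a next to C8a carries the acyl carbon C4. This is the pattern left by an aryne across C8–C8a, flanked by the C7 methoxy group and by a tether on C4a, that takes up an oxygen nucleophile at C8a and an electrophilic chlorine at C8.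
3. 14 ⇐ enol 9 (enolate oxygen closes O1–C8a on the aryne, C2Cl6 delivers Cl to C8) ⇐ C‑formylation of deoxybenzoin 8 ⇐ aldehyde 5 + benzylic Grignard 6, then oxidation ⇐ 2‑bromo‑3‑methoxyphenol 1 (retro‑Brook silylation, ortho‑formylation, triflation).
4. Ring order: all benzene rings are bought; the pyranone ring of unit 1 is the only ring made (step 7); both rings of the unit 2 chromone come intact from genistein.

Key step: step 7

Assumption: (4‑bromobenzyl)magnesium bromide is taken as a commercial ether solution (otherwise made from 4‑bromobenzyl bromide and magnesium in Et2O); chromone numbering is used for both isoflavone halves.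

**Route**

Step 1
Reactants: 1 2‑bromo‑3‑methoxyphenol
Product: 3 3‑methoxy‑2‑(trimethylsilyl)phenol, via aryl silyl ether 2 (not isolated)
Conditions: HN(SiMe3)2, THF, reflux, then evaporation; n‑BuLi, THF, −78 °C → rt; aq. NH4Cl
Reagents that add atoms: hexamethyldisilazane, C[Si](C)(C)N[Si](C)(C)C
Why: O‑silylation, bromine–lithium exchange and 1,3 O→C silyl shift (retro‑Brook rearrangement), driven by the exchange of an aryllithium for a lithium phenoxide, should place silicon on the carbon between the two oxygen substituents without any electrophilic step that could attack the arylsilane.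

Step 2
Reactants: 3 3‑methoxy‑2‑(trimethylsilyl)phenol
Product: 4 2‑hydroxy‑4‑methoxy‑3‑(trimethylsilyl)benzaldehyde
Conditions: MgCl2, Et3N, (CH2O)n, MeCN, reflux; cold 1 M HCl
Reagents that add atoms: paraformaldehyde (as formaldehyde), C=O
Why: Casnati–Skattebøl ortho‑formylation: the magnesium phenoxide delivers formaldehyde to the only free ortho carbon and a second formaldehyde accepts the hydride, under basic conditions that 2‑silylphenols are known to tolerate.

Step 3
Reactants: 4 2‑hydroxy‑4‑methoxy‑3‑(trimethylsilyl)benzaldehyde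
Product: 5 6‑formyl‑3‑methoxy‑2‑(trimethylsilyl)phenyl trifluoromethanesulfonate
Conditions: Tf2O, pyridine, CH2Cl2, 0 °C → rt
Reagents that add atoms: trifluoromethanesulfonic anhydride, O=S(=O)(OS(=O)(=O)C(F)(F)F)C(F)(F)F
Why: O‑sulfonylation of the phenol, the usual last step towards ortho‑silyl aryl triflates; the triflate also deactivates the ring and so protects the C–Si bond in later acidic work‑ups.

Step 4
Reactants: 5 6‑formyl‑3‑methoxy‑2‑(trimethylsilyl)phenyl trifluoromethanesulfonate; 6 (4‑bromobenzyl)magnesium bromide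
Product: 7 (±)‑6‑[2‑(4‑bromophenyl)‑1‑hydroxyethyl]‑3‑methoxy‑2‑(trimethylsilyl)phenyl trifluoromethanesulfonate
Conditions: 6 (1.1 equiv), THF/Et2O, −78 °C; aq. NH4Cl
Reagents that add atoms: none
Why: Grignard 1,2‑addition to the aldehyde at a temperature at which aryl triflate, aryl bromide and arylsilane are inert; the carbinol centre forms racemic and is removed in step 5.

Step 5
Reactants: 7 (±)‑6‑[2‑(4‑bromophenyl)‑1‑hydroxyethyl]‑3‑methoxy‑2‑(trimethylsilyl)phenyl trifluoromethanesulfonate
Product: 8 6‑[2‑(4‑bromophenyl)acetyl]‑3‑methoxy‑2‑(trimethylsilyl)phenyl trifluoromethanesulfonate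
Conditions: Dess–Martin periodinane, CH2Cl2, rt
Reagents that add atoms: none
Why: Dess–Martin oxidation of a secondary benzylic alcohol under near‑neutral conditions; this gives the deoxybenzoin without the Friedel–Crafts acylation of an arylsilane, in which acyl‑desilylation at the silicon‑bearing carbon would compete.

Step 6
Reactants: 8 6‑[2‑(4‑bromophenyl)acetyl]‑3‑methoxy‑2‑(trimethylsilyl)phenyl trifluoromethanesulfonate
Product: 9 (Z)‑2‑(4‑bromophenyl)‑3‑hydroxy‑1‑[4‑methoxy‑2‑(trifluoromethylsulfonyloxy)‑3‑(trimethylsilyl)phenyl]prop‑2‑en‑1‑one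
Conditions: LiN(SiMe3)2, THF, −78 °C; HCO2CH2CF3, −78 → 0 °C; cold 1 M HCl; dried azeotropically (toluene)
Reagents that add atoms: 2,2,2‑trifluoroethyl formate, O=COCC(F)(F)F
Why: crossed Claisen C‑formylation of the lithium enolate at low temperature, in which the leaving group is the weakly nucleophilic trifluoroethoxide (ethoxide from NaH/ethyl formate could cleave the aryl triflate); acidification should give the hydrogen‑bonded (Z)‑enol.

Step 7
Reactants: 9 (Z)‑2‑(4‑bromophenyl)‑3‑hydroxy‑1‑[4‑methoxy‑2‑(trifluoromethylsulfonyloxy)‑3‑(trimethylsilyl)phenyl]prop‑2‑en‑1‑one; 10 hexachloroethane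
Product: 14 3‑(4‑bromophenyl)‑8‑chloro‑7‑methoxychromen‑4‑one, via sodium enolate 11 (not isolated), via aryne 12 (not isolated), via C8 arylsodium 13 (not isolated)
Conditions: NaH (1.0 equiv), THF, 0 °C, until gas evolution stops; then C2Cl6 (3 equiv), CsF (3 equiv, dried), 18‑crown‑6, THF, 0 °C → rt
Reagents that add atoms: none
Why: Proposed new method: NaH first turns the enol into its sodium enolate 11 with loss of H2, so that fluoride meets no acidic hydrogen (an enol O–H would give HF/bifluoride and protonate C8); fluoride then attacks silicon at C8, triflate leaves from C8a, and the aryne 12 is intercepted by the enolate oxygen at C8a to give the C8 anion 13, which abstracts chlorine from C2Cl6 with release of C2Cl4 and chloride. The closest known reaction types are ring closures of tethered oxygen and nitrogen nucleophiles onto arynes and three‑component aryne couplings in which the aryl anion is quenched by a halogen donor; their combination in a chromone‑forming step is the untested part. The pyranone ring closes by in‑plane attack of oxygen on the aryne carbon in a six‑membered transition state that is exo to the C8–C8a bond (6‑exo‑dig in Baldwin's terms), and no stereocentre is formed. The step needs oxygen at C8a and the charge at C8: the tether on C4a can reach only C8a, and the C7 methoxy group polarises the aryne in the same sense (nucleophile meta to it, carbanion ortho to it), while attack through the enolate carbon would require a four‑membered ring. It also needs chlorine transfer to outrun protonation, which the H2‑releasing deprotonation, THF in place of the C–H acidic acetonitrile, dried CsF and excess C2Cl6 are meant to secure, the carbanion being made more selective by its two flanking oxygens.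

Step 8
Reactants: 15 genistein
Product: 16 5,7‑dimethoxy‑3‑(4‑methoxyphenyl)chromen‑4‑one
Conditions: Me2SO4 (excess), K2CO3, acetone, reflux (prolonged)
Reagents that add atoms: dimethyl sulfate, COS(=O)(=O)OC
Why: Williamson O‑methylation of all three phenols; the chelated 5‑OH reacts last and needs excess reagent and long heating.

Step 9
Reactants: 16 5,7‑dimethoxy‑3‑(4‑methoxyphenyl)chromen‑4‑one
Product: 17 8‑bromo‑5,7‑dimethoxy‑3‑(4‑methoxyphenyl)chromen‑4‑one
Conditions: N‑bromosuccinimide (1.05 equiv), DMF, 0 °C → rt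
Reagents that add atoms: N‑bromosuccinimide, O=C1CCC(=O)N1Br
Why: electrophilic aromatic bromination, which in 5,7‑dimethoxychromones goes to C8 (para to the 5‑methoxy group, C6 being enclosed by two methoxy groups); the phloroglucinol‑type ring A is far more reactive than the anisyl ring.

Step 10
Reactants: 17 8‑bromo‑5,7‑dimethoxy‑3‑(4‑methoxyphenyl)chromen‑4‑one
Product: 19 8‑hydroxy‑5,7‑dimethoxy‑3‑(4‑methoxyphenyl)chromen‑4‑one, via pinacol boronate 18 (not isolated)
Conditions: Pd(OAc)2 (cat.), SPhos, B2pin2, KOAc, dioxane, 90 °C; filtration and evaporation; then Me3NO, THF, 50 °C; aqueous work‑up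
Reagents that add atoms: bis(pinacolato)diboron, CC1(C)OB(OC1(C)C)B1OC(C)(C)C(C)(C)O1 (boryl group of 18); trimethylamine N‑oxide, C[N+](C)(C)[O-] (oxygen of 19)
Why: Miyaura borylation with a ligand suited to flanked, electron‑rich aryl bromides, followed by C–B oxidation with an amine N‑oxide (ate complex, 1,2‑aryl shift to oxygen), a non‑basic oxidant that should spare the pyranone C2=C3 bond that alkaline peroxide could attack.

Step 11
Reactants: 14 3‑(4‑bromophenyl)‑8‑chloro‑7‑methoxychromen‑4‑one; 19 8‑hydroxy‑5,7‑dimethoxy‑3‑(4‑methoxyphenyl)chromen‑4‑one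
Product: 20 8‑[4‑(8‑chloro‑7‑methoxy‑4‑oxochromen‑3‑yl)phenoxy]‑5,7‑dimethoxy‑3‑(4‑methoxyphenyl)chromen‑4‑one
Conditions: CuI (cat.), picolinic acid (cat.), K3PO4, DMSO, 90 °C, argon
Reagents that add atoms: none
Why: Ullmann‑type C–O coupling with the copper/picolinic acid system, which accepts 2,6‑disubstituted phenols; the unhindered aryl bromide should react in preference to the flanked, electron‑rich C8 chloride.

Step 12
Reactants: 20 8‑[4‑(8‑chloro‑7‑methoxy‑4‑oxochromen‑3‑yl)phenoxy]‑5,7‑dimethoxy‑3‑(4‑methoxyphenyl)chromen‑4‑one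
Product: 21 Bisoflavolin H
Conditions: BBr3 (excess), CH2Cl2, −78 °C → rt; MeOH, then water
Reagents that add atoms: none
Why: Lewis acid cleavage of the four aryl methyl ethers (bromide attacks the methyl group of each boron–ether complex), to which the diaryl ether, the aryl chloride and both chromone rings are inert; the low starting temperature limits acid‑induced ring opening and reclosure of the 5,7,8‑trioxygenated half.

**Compound list**

1 | 2‑bromo‑3‑methoxyphenol | COc1cccc(O)c1Br | starting material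
2 | (2‑bromo‑3‑methoxyphenoxy)trimethylsilane | COc1cccc(O[Si](C)(C)C)c1Br | intermediate
3 | 3‑methoxy‑2‑(trimethylsilyl)phenol | COc1cccc(O)c1[Si](C)(C)C | intermediate
4 | 2‑hydroxy‑4‑methoxy‑3‑(trimethylsilyl)benzaldehyde | COc1ccc(C=O)c(O)c1[Si](C)(C)C | intermediate
5 | 6‑formyl‑3‑methoxy‑2‑(trimethylsilyl)phenyl trifluoromethanesulfonate | COc1ccc(C=O)c(OS(=O)(=O)C(F)(F)F)c1[Si](C)(C)C | intermediate
6 | (4‑bromobenzyl)magnesium bromide | Br[Mg]Cc1ccc(Br)cc1 | starting material
7 | (±)‑6‑[2‑(4‑bromophenyl)‑1‑hydroxyethyl]‑3‑methoxy‑2‑(trimethylsilyl)phenyl trifluoromethanesulfonate (racemic) | COc1ccc(C(O)Cc2ccc(Br)cc2)c(OS(=O)(=O)C(F)(F)F)c1[Si](C)(C)C | intermediate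
8 | 6‑[2‑(4‑bromophenyl)acetyl]‑3‑methoxy‑2‑(trimethylsilyl)phenyl trifluoromethanesulfonate | COc1ccc(C(=O)Cc2ccc(Br)cc2)c(OS(=O)(=O)C(F)(F)F)c1[Si](C)(C)C | intermediate
9 | (Z)‑2‑(4‑bromophenyl)‑3‑hydroxy‑1‑[4‑methoxy‑2‑(trifluoromethylsulfonyloxy)‑3‑(trimethylsilyl)phenyl]prop‑2‑en‑1‑one | O/C=C(/c1ccc(Br)cc1)C(=O)c1ccc(OC)c([Si](C)(C)C)c1OS(=O)(=O)C(F)(F)F | intermediate
10 | hexachloroethane | ClC(Cl)(Cl)C(Cl)(Cl)Cl | starting material
11 | sodium (Z)‑2‑(4‑bromophenyl)‑3‑[4‑methoxy‑2‑(trifluoromethylsulfonyloxy)‑3‑(trimethylsilyl)phenyl]‑3‑oxoprop‑1‑en‑1‑olate | [Na+].[O-]/C=C(/c1ccc(Br)cc1)C(=O)c1ccc(OC)c([Si](C)(C)C)c1OS(=O)(=O)C(F)(F)F | intermediate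
12 | sodium (Z)‑2‑(4‑bromophenyl)‑3‑(4‑methoxy‑2,3‑didehydrophenyl)‑3‑oxoprop‑1‑en‑1‑olate (aryne across C8–C8a) | [Na+].[O-]/C=C(/c1ccc(Br)cc1)C(=O)C1=CC=C(OC)C#C1 | intermediate
13 | [3‑(4‑bromophenyl)‑7‑methoxy‑4‑oxochromen‑8‑yl]sodium (C8 aryl anion) | [Na]c1c(OC)ccc2c(=O)c(-c3ccc(Br)cc3)coc12 | intermediate
14 | 3‑(4‑bromophenyl)‑8‑chloro‑7‑methoxychromen‑4‑one | O=c1c(-c2ccc(Br)cc2)coc2c(Cl)c(OC)ccc12 | intermediate
15 | genistein | O=c1c(-c2ccc(O)cc2)coc2cc(O)cc(O)c12 | starting material
16 | 5,7‑dimethoxy‑3‑(4‑methoxyphenyl)chromen‑4‑one | COc1ccc(-c2coc3cc(OC)cc(OC)c3c2=O)cc1 | intermediate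
17 | 8‑bromo‑5,7‑dimethoxy‑3‑(4‑methoxyphenyl)chromen‑4‑one | COc1ccc(-c2coc3c(Br)c(OC)cc(OC)c3c2=O)cc1 | intermediate
18 | 5,7‑dimethoxy‑3‑(4‑methoxyphenyl)‑8‑(4,4,5,5‑tetramethyl‑1,3,2‑dioxaborolan‑2‑yl)chromen‑4‑one | COc1ccc(-c2coc3c(B4OC(C)(C)C(C)(C)O4)c(OC)cc(OC)c3c2=O)cc1 | intermediate
19 | 8‑hydroxy‑5,7‑dimethoxy‑3‑(4‑methoxyphenyl)chromen‑4‑one | COc1ccc(-c2coc3c(O)c(OC)cc(OC)c3c2=O)cc1 | intermediate
20 | 8‑[4‑(8‑chloro‑7‑methoxy‑4‑oxochromen‑3‑yl)phenoxy]‑5,7‑dimethoxy‑3‑(4‑methoxyphenyl)chromen‑4‑one | COc1ccc(-c2coc3c(Oc4ccc(-c5coc6c(Cl)c(OC)ccc6c5=O)cc4)c(OC)cc(OC)c3c2=O)cc1 | intermediate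
21 | Bisoflavolin H | O=c1c(-c2ccc(Oc3c(O)cc(O)c4c(=O)c(-c5ccc(O)cc5)coc34)cc2)coc2c(Cl)c(O)ccc12 | target

**Step count and risks**

Total step count: 12. Longest linear sequence: 9 (steps 1–7, 11, 12).

Steps most likely to fail:

1. Step 7 (new method). What may go wrong:
   - protonation of the C8 carbanion by adventitious water instead of chlorine transfer;
   - chlorination of the enolate carbon by C2Cl6 before the aryne forms;
   - loss or transfer of the triflyl group;
   - a chelated, U‑shaped enolate that cannot reach C8a (the crown ether is there to loosen it);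
   - direct displacement of triflate by the enolate without aryne formation, which leaves silicon on C8.

   The fallback uses known reactions only, sets out from 8 and returns at 14. The triflate of 8 would be cleaved with Et4NOH in aqueous dioxane at room temperature to give 2‑(4‑bromophenyl)‑1‑[2‑hydroxy‑4‑methoxy‑3‑(trimethylsilyl)phenyl]ethanone F1. Heating with N,N‑dimethylformamide dimethyl acetal in toluene, the classical enaminone ring closure of 2‑hydroxydeoxybenzoins, should then give 3‑(4‑bromophenyl)‑7‑methoxy‑8‑(trimethylsilyl)chromen‑4‑one F2. Ipso‑chlorodesilylation with N‑chlorosuccinimide in MeCN, at the carbon activated by O1 and the C7 methoxy group, would lead to 14.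

2. Step 11. What may go wrong: slow C–O bond formation at the doubly ortho‑substituted phenoxide, base‑induced opening of a pyranone ring at 90 °C, oxidation of the electron‑rich phenol, and reductive loss of bromine.

   The fallback replaces the aryl halide coupling by an oxidative coupling at room temperature, sets out from 14 and returns at 20. Miyaura borylation of the carbon–bromine bond of 14 (Pd(dppf)Cl2, B2pin2, KOAc, dioxane, 80 °C; the C8 chloride should stay) would give 8‑chloro‑7‑methoxy‑3‑[4‑(4,4,5,5‑tetramethyl‑1,3,2‑dioxaborolan‑2‑yl)phenyl]chromen‑4‑one F3. Oxidative removal of pinacol (NaIO4, NH4OAc, acetone/water) would give [4‑(8‑chloro‑7‑methoxy‑4‑oxochromen‑3‑yl)phenyl]boronic acid F4. Chan–Lam coupling with phenol 19 (Cu(OAc)2, pyridine, 4 Å molecular sieves, CH2Cl2, rt) would then give 20.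

3. Step 10. What may go wrong: sluggish oxidative addition into the flanked, electron‑rich carbon–bromine bond with competing hydrodebromination, and protodeborylation of the hindered boronate before it is oxidised.

   The fallback brings in the C8 oxygen through a carbonyl group instead of boron, sets out from 16 and returns at 19. Rieche formylation (Cl2CHOMe, TiCl4, CH2Cl2, 0 °C) should give 5,7‑dimethoxy‑3‑(4‑methoxyphenyl)‑4‑oxochromene‑8‑carbaldehyde F5. Baeyer–Villiger oxidation of this electron‑rich aldehyde with mCPBA (Dakin‑type aryl migration) would give 5,7‑dimethoxy‑3‑(4‑methoxyphenyl)‑4‑oxochromen‑8‑yl formate F6. Brief methanolysis (K2CO3, MeOH, 0 °C) would release 19.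

**Further compounds**

F1 | step 7 | 2‑(4‑bromophenyl)‑1‑[2‑hydroxy‑4‑methoxy‑3‑(trimethylsilyl)phenyl]ethanone | COc1ccc(C(=O)Cc2ccc(Br)cc2)c(O)c1[Si](C)(C)C
F2 | step 7 | 3‑(4‑bromophenyl)‑7‑methoxy‑8‑(trimethylsilyl)chromen‑4‑one | COc1ccc2c(=O)c(-c3ccc(Br)cc3)coc2c1[Si](C)(C)C
F3 | step 11 | 8‑chloro‑7‑methoxy‑3‑[4‑(4,4,5,5‑tetramethyl‑1,3,2‑dioxaborolan‑2‑yl)phenyl]chromen‑4‑one | COc1ccc2c(=O)c(-c3ccc(B4OC(C)(C)C(C)(C)O4)cc3)coc2c1Cl
F4 | step 11 | [4‑(8‑chloro‑7‑methoxy‑4‑oxochromen‑3‑yl)phenyl]boronic acid | COc1ccc2c(=O)c(-c3ccc(B(O)O)cc3)coc2c1Cl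
F5 | step 10 | 5,7‑dimethoxy‑3‑(4‑methoxyphenyl)‑4‑oxochromene‑8‑carbaldehyde | COc1ccc(-c2coc3c(C=O)c(OC)cc(OC)c3c2=O)cc1
F6 | step 10 | 5,7‑dimethoxy‑3‑(4‑methoxyphenyl)‑4‑oxochromen‑8‑yl formate | COc1ccc(-c2coc3c(OC=O)c(OC)cc(OC)c3c2=O)cc1
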